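The vessel is closed and stirred at one temperature, and in it starting material meets partner over the catalyst.

| flask | starting material | partner | free catalyst | time |
|---|---|---|---|---|
| alpha | 0.0500 M | 0.0600 M | 0.00500 M |  |
| zeta | 0.0200 M | 0.0300 M | 0.00500 M |  |
| delta | 0.0500 M | 0.120 M | 0.00500 M |  |
| gamma | 0.150 M | 0.0300 M | 0.00500 M | 120 min |

| run | time / min | [product] / M |
|---|---|---|
| alpha run | 4.8 | 0.00318 |
| alpha run | 8.2 | 0.00513 |
| alpha run | 14 | 0.00740 |
| alpha run | 24 | 0.01017 |
| alpha run | 41 | 0.01316 |
| alpha run | 70 | 0.01611 |
| alpha run | 120 | 0.01873 |
| zeta run | 4.8 | 6.2 × 10⁻⁴ |
| zeta run | 8.2 | 9.3 × 10⁻⁴ |
| zeta run | 14 | 0.00167 |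
| zeta run | 24 | 0.00314 |
| zeta run | 41 | 0.00397 |
| zeta run | 70 | 0.00540 |
| zeta run | 120 | 0.00645 |
| delta run | 4.8 | 0.00595 |
| delta run | 8.2 | 0.00966 |
| delta run | 14 | 0.01352 |
| delta run | 24 | 0.01837 |
| delta run | 41 | 0.02259 |
| delta run | 70 | 0.02597 |
| delta run | 120 | 0.02806 |

(readings scatter by 2 × 10⁻⁴ M)

1. apparent order in [starting material] of the starting rate, round the charge of the alpha run (the rate where two percent of its starting material have turned into product) (one fixed amount of product, the same in the runs compared)
2. apparent order in [partner] of the starting rate, round the charge of the alpha run (the rate where two percent of its starting material have turned into product)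
3. product in the gamma run at 120 min, as a share of the starting material charged
4. which of these the readings show (the catalyst wakes slowly / two substrates go astray together / nothing beyond the main steps / the second partner pairs with itself / the product binds the second partner)

- Overall: starting material + partner -> product, with free catalyst as catalyst.
- Constant volume, constant temperature.
- "The second partner" is partner.
- An order is taken over about fifteen percent of the charge, up and down.

This reckoning supposes two ways out for starting material: product, at a rate k·S·R, and straying with itself, at a rate proportional to S·S. Dividing one rate by the other removes time: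

strayed per product made = ρ·S/R

Here ρ is the stray constant over k.

The first alpha reading, divided by its time and by the charges less half of that product, gives k:

k = (0.00318 M / 4.8 min) / (mean S × mean R) = 0.234 M⁻¹ min⁻¹

The last alpha interval, with its rate divided by k and by the partner left, reads as follows at its middle: product 34.8% of the charge, starting material left 10.5%, strayed 54.7%. Strayed per product, divided by a rough mean of S/R between the start and that point, gives the reading:

ρ = 3.28

This reading is the stray constant over k, the selectivity factor.

In the gamma flask, ρ·S/R starts at 16.4, so this reckoning takes straying as the exit of starting material. The partner then follows: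

share of partner left = (1 + ρ·k·S charge·t)^(−1/ρ)

Which numbers matter for gamma? The catalyst charge is the same in every run, so it rides inside k. Time sits in a logarithm: twice the time gives a gamma share of 12.8%. Twice ρ at the same k gives 8.01%. Twice k at the same stray constant gives 16.1%. So k and ρ count most. With the values read, the partner left is 43.9%, and product is 11.2% of the starting material.

The forecast gives orders of 1.02 and 1.06, a gamma share of 10.6% (from 9.3% to 12.2%), and the verdict two substrates go astray together, on the ground that “A loss second order in S, about 0.8[S]², reproduces all the late rates.” Its share is lower than this reckoning's.

The flask gives orders of 1.0 and 1.1, a gamma share of 9.99%, and two substrates go astray together.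

    2 free catalyst ⇌ catalyst dimer, settled at all times (64.80 M⁻¹)
    catalyst dimer + starting material + partner → product + catalyst dimer (346.2 M⁻² min⁻¹)
    2 starting material → homo dimer (0.5214 M⁻¹ min⁻¹)

Without the path from two starting material to homo dimer, the gamma share rises from 9.99% to 19.7%, which is above the forecast's top of 12.2%, so that run would have made the forecast wrong. With the path and the ρ of 3.28 read from alpha, gamma starts at 16.4 strayed per product. The same ρ gives the delta flask 1.37 at its start, and the delta run reads 56.1% of its starting material as product at 120 min.

The runs were computed for an exercise; scatter was added.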